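| flask | substrate | free catalyst | remark | time |
|---|---|---|---|---|
| beta | 20 mM | 2 mM | run made earlier |  |
| gamma | 13 mM | 2 mM | run made earlier |  |
| theta | 30 mM | 2 mM | run made earlier |  |
| blue | 20 mM (fed, over 4.00 h) | 2.0 mM | all but substrate at the start; substrate goes in evenly over 4.00 h, the run ends at 4.0 h | 4.0 h |
| ochre | 20 mM | 2.0 mM | everything together in a closed stirred flask, run for 4.0 h | 4.0 h |
| grey | 20 mM | 2.0 mM | one stirred flow tank at steady state, fed with the mixture as stated, mean residence time 4.0 h |  |

| run | time / h | product / % | substrate / % |
|---|---|---|---|
| beta | 0.167 | 1.7 | 93.2 |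
| beta | 0.500 | 7.5 | 86.1 |
| beta | 0.833 | 13.2 | 79.8 |
| beta | 1.33 | 23.2 | 71.9 |
| beta | 2.00 | 34.1 | 60.7 |
| beta | 2.50 | 42.3 | 53.2 |
| gamma | 0.200 | 2.3 | 91.5 |
| gamma | 0.667 | 12.2 | 79.6 |
| gamma | 1.00 | 20.7 | 72.3 |
| gamma | 2.00 | 40.6 | 52.2 |
| gamma | 2.50 | 50.5 | 43.9 |
| gamma | 3.00 | 58.6 | 36.2 |
| theta | 0.500 | 6.1 | 89.2 |
| theta | 1.00 | 12.9 | 82.2 |
| theta | 1.50 | 19.4 | 75.2 |
| theta | 2.00 | 27.4 | 68.2 |
| theta | 2.50 | 32.8 | 62.5 |
| theta | 3.00 | 39.6 | 56.3 |

(readings scatter by 0.3 percentage points)

- the stated concentrations are those of everything mixed, before any reaction; amounts are the same in each set-up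
- the feed brings no volume worth counting
- the earlier runs were made in a closed, stirred flask

- the set-up with the highest amount of product at the outlet or at the end, in percent of the substrate put in ("none" if the first two lie within 2 percentage points) (blue / ochre / grey / none)
- amount of product at the outlet or at the end, in percent of the substrate put in, blue
- amount of product at the outlet or at the end, in percent of the substrate put in, ochre
- amount of product at the outlet or at the end, in percent of the substrate put in, grey

Keep books on the substrate. In the beta run at 2.50 h, product stands at 8.46 mM, more than the 2 mM of free catalyst charged, so the catalyst comes back and substrate is the limiting reagent. Its entries are free, held on the catalyst, and product. At that reading, free substrate and product leave a gap of 0.900 mM, less than the catalyst charged, and I read that gap as the held entry.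

I take the product rate as V S/(K+S), with S the free substrate, V the ceiling and K a constant of the catalyst. Integrated, this says that free substrate standing at S falls to a later value s in a time (S − s)/V + τ ln(S/s). Here τ = K/V is the tail time, the time S takes to fall by a factor e once it stands well below K. With product gained standing for S − s, gamma from its second reading to its last and theta from its first to its last give V = 5.74 mM/h and τ = 1.63 h, so K = 9.33 mM.

Ochre is beta carried on. From beta's last S of 10.6 mM, my rule brings ochre to 6.67 mM, a third of the charge, at 3.95 h. The catalyst then holds 0.833 mM, and product closes the books at 62.5 %, which I take as my figure for ochre at 4.0 h. Blue is fed at 5.00 mM/h, less than V, and starts with no substrate, while ochre starts with its whole 20 mM, so I put ochre above it.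

The forecast also says ochre, with 43 % for blue, 64 % for ochre and 55 % for grey, on the ground that “product rates saturate”. Its ochre is higher than mine, and it works with 5.2 mM/h and 7 mM where I have 5.74 mM/h and 9.33 mM.

The flask gives 39.4 % for blue, 62.8 % for ochre and 52.3 % for grey, so ochre leads, as forecast.

    substrate + free catalyst → catalyst intermediate (k = 290 /M/h)
    catalyst intermediate → free catalyst + product (k = 3.00 /h)

In ochre at 4.00 h, substrate stands at 33.1 %, product at 62.8 %, and the catalyst intermediate holds 0.813 mM. From beta's last reading, the rule reaches that substrate at 3.96 h. Now leave the ochre flask standing until 15 h, where its free substrate reads 0.11 % of the charge. The same rule reaches that level at 14.3 h, and the tail term makes up 10.07 h of that. At 15 h, that flask holds product at 99.9 %.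

All runs are calculated from invented constants.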